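The route builds ring B (the isobutyryl ring) onto ring A instead of joining two finished phloroglucinols. Ring B carries oxygen on C2′, C4′ and C6′. The bridge carbon C1′ and the isopentyl carbon C3′ therefore each lie between two C–O carbons. A polarised ynol ether and a 3-oxygenated vinylketene deliver exactly this alternation. The precursor is a 3-benzyloxycyclobutenone that bears the fully benzylated ring A as its 2-arylmethyl group. In one thermal operation it combines with isopentyl triisopropylsiloxyacetylene to form C3′–C4′, C1′–C2′ and C4′–C5′, and the ring aromatises. This leaves OH, OTIPS and OBn distinct and C5′–H free for the isobutyryl group.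

Key step: step 9

Remarks on the chemistry:
- Ring A is the acetyl ring. Ring B is numbered C1′ (bridge CH2), C2′ (O), C3′ (isopentyl), C4′ (O), C5′ (isobutyryl), C6′ (O).
- ArBn stands for 3-acetyl-2,4-bis(benzyloxy)-6-methoxy-5-methylphenyl.
- The target has no stereocentre. Enolised four-membered diones are drawn as the tautomer named.
- The three starting materials are assumed to be catalogue compounds.

Step 1
Reactants: 1 2-methylbenzene-1,3,5-triol (2-methylphloroglucinol)
Product: 2 1-(2,4,6-trihydroxy-3-methylphenyl)ethan-1-one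
Conditions: Ac2O (1.0 equiv), BF3·OEt2, rt; aq. NaOAc
Reagents that add atoms: acetic anhydride, CC(=O)OC(C)=O
Why: Friedel–Crafts C-acylation of a phloroglucinol, in which the two free ring carbons of 1 are equivalent, the first acyl group (held as a chelated o-hydroxyketone) deactivates the ring towards a second one, and starting from the C-methylated triol avoids an unselective nuclear methylation.

Step 2
Reactants: 2 1-(2,4,6-trihydroxy-3-methylphenyl)ethan-1-one
Product: 3 1-(2,6-dihydroxy-4-methoxy-3-methylphenyl)ethan-1-one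
Conditions: Me2SO4 (1.0 equiv), K2CO3 (1.0 equiv), acetone, rt to reflux
Reagents that add atoms: dimethyl sulfate, COS(=O)(=O)OC
Why: Williamson O-methylation with one equivalent of reagent, selective because the 4-OH para to the acetyl group is the most acidic hydroxyl while the two hydroxyls flanking the acetyl group share its hydrogen bond and are shielded.

Step 3
Reactants: 3 1-(2,6-dihydroxy-4-methoxy-3-methylphenyl)ethan-1-one
Product: 4 1-{3-[(dimethylamino)methyl]-2,6-dihydroxy-4-methoxy-5-methylphenyl}ethan-1-one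
Conditions: 37% aq. HCHO, 40% aq. Me2NH, EtOH, 0 °C to rt
Reagents that add atoms: formaldehyde, C=O; dimethylamine, CNC
Why: Mannich aminomethylation at C5 of 3, the only unsubstituted ring carbon, which lies ortho to one hydroxyl and para to the other and is far more nucleophilic than the acetyl methyl group under these near-neutral conditions.

Step 4
Reactants: 4 1-{3-[(dimethylamino)methyl]-2,6-dihydroxy-4-methoxy-5-methylphenyl}ethan-1-one
Product: 5 (3-acetyl-2,4-dihydroxy-6-methoxy-5-methylphenyl)-N,N,N-trimethylmethanaminium iodide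
Conditions: MeI (3 equiv), Et2O–CH2Cl2, rt, dark; filter
Reagents that add atoms: iodomethane, CI
Why: Menshutkin quaternisation of the benzylic amine in a low-polarity medium, which makes NMe3 the leaving group, a tertiary amine that can neither open nor condense with the four-membered dione of step 6, and lets the quinone methide form near room temperature.

Step 5
Reactants: 6 3-ethoxycyclobut-2-en-1-one
Product: 7 cyclobutane-1,3-dione
Conditions: 1 M aq. HCl, 0 °C to rt; concentrate cold, use at once
Reagents that add atoms: water, O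
Why: Acid hydrolysis of a vinylogous ester (water adds at C3, ethanol leaves), the established preparation of this dione, which is made fresh because it stores poorly.

Step 6
Reactants: 5 (3-acetyl-2,4-dihydroxy-6-methoxy-5-methylphenyl)-N,N,N-trimethylmethanaminium iodide; 7 cyclobutane-1,3-dione
Product: 9 2-[(3-acetyl-2,4-dihydroxy-6-methoxy-5-methylphenyl)methyl]-3-hydroxycyclobut-2-en-1-one, via ortho-quinone methide 8 (not isolated)
Conditions: 7 (2 equiv), K2CO3 (3 equiv), DMF, 0 °C to rt; cold 1 M HCl work-up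
Reagents that add atoms: none
Why: Base-induced 1,4-elimination of NMe3 gives quinone methide 8, which C2 of the dione enolate captures at the exocyclic CH2 in a Michael addition of the type known for tetronic acids, 4-hydroxycoumarins, Meldrum's acid and five- and six-membered 1,3-diones, where O-attack is reversible, C-attack rearomatises ring A, the fully substituted ring A cannot self-condense and excess 7 suppresses double alkylation.

Step 7
Reactants: 9 2-[(3-acetyl-2,4-dihydroxy-6-methoxy-5-methylphenyl)methyl]-3-hydroxycyclobut-2-en-1-one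
Product: 10 2-(ArBn-methyl)-3-(benzyloxy)cyclobut-2-en-1-one
Conditions: BnBr (3.6 equiv), Cs2CO3 (3.6 equiv), DMF, 0 °C to rt
Reagents that add atoms: benzyl bromide, BrCc1ccccc1
Why: Williamson benzylation of two phenoxides and of a vinylogous carboxylate, in which loss of the enol proton gives directly the C2-substituted anion with two equivalent oxygens, which reacts at oxygen like a caesium carboxylate in DMF because C-benzylation would sacrifice the vinylogous-acid resonance and create a quaternary carbon in a strained, non-enolisable dione.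

Step 8
Reactants: 11 ethyl 4-methylpentanoate
Product: 14 triisopropyl[(5-methylhex-1-yn-1-yl)oxy]silane, via lithium dibromoenolate 12 (not isolated), via lithium ynolate 13 (not isolated)
Conditions: CH2Br2, LiTMP, THF, −78 °C; then n-BuLi, −78 to 0 °C; then TIPSOTf, −78 °C to rt
Reagents that add atoms: dibromomethane, BrCBr; triisopropylsilyl trifluoromethanesulfonate, CC(C)[Si](C(C)C)(C(C)C)OS(=O)(=O)C(F)(F)F
Why: Kowalski ynolate formation, in which acylation of LiCHBr2 gives enolate 12, bromine–lithium exchange triggers the 1,2-shift of the isopentyl group with loss of LiBr to ynolate 13, and the bulky silyl triflate traps 13 on oxygen.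

Step 9
Reactants: 10 2-(ArBn-methyl)-3-(benzyloxy)cyclobut-2-en-1-one; 14 triisopropyl[(5-methylhex-1-yn-1-yl)oxy]silane
Product: 19 1-[2,6-bis(benzyloxy)-3-{[6-(benzyloxy)-4-hydroxy-3-(3-methylbutyl)-2-(triisopropylsiloxy)phenyl]methyl}-4-methoxy-5-methylphenyl]ethan-1-one, via vinylketene 15 (not isolated), via vinylcyclobutenone 16 (not isolated), via dienylketene 17 (not isolated), via cyclohexadienone 18 (not isolated)
Conditions: 14 (2 equiv), toluene (0.5 M), sealed tube, argon, 140 °C
Reagents that add atoms: none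
Why: Proposed new method: heating opens 10 by four-electron electrocyclic cleavage of its C1–C4 bond to vinylketene 15, the ketene C=C of which adds siloxyalkyne 14 in a (2+2) cycloaddition to vinylcyclobutenone 16, a second four-electron opening gives dienylketene 17, and six-electron electrocyclisation to 18 followed by enolisation delivers phenol 19. The closest known reaction type is the Danheiser benzannulation of 3-alkyl- and 2,3-dialkylcyclobutenones with triisopropylsiloxyalkynes, which gives resorcinol monosilyl ethers; not yet shown is a 3-alkoxycyclobutenone as the vinylketene source, whose vinylogous-ester stabilisation should raise the opening temperature without changing the pericyclic sequence, as squarate-derived 2,3-dialkoxycyclobutenones open in the same temperature range. Ring B is closed by the 6π electrocyclisation, which forms C4′–C5′ after the (2+2) step has formed C3′–C4′ and C1′–C2′. No stereocentre is created in 19: the quaternary carbon of racemic 16 is lost on opening, and because that opening is reversible only the dienylketene with the benzyloxyvinyl group turned towards the ketene is drained to product. The selectivity required is the orientation of the (2+2) step, and the polarisation of the partners secures it: the isopentyl-bearing carbon of the ynol ether is its nucleophilic end and bonds to the electrophilic ketene carbonyl carbon, so isopentyl ends up ortho to the new hydroxyl and the siloxy carbon next to the bridge carbon. Complete O-protection of ring A, the robust benzyl enol ether and an excess of 14 keep the ketene from being consumed by hydroxyl groups, the product phenol included.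

Step 10
Reactants: 19 1-[2,6-bis(benzyloxy)-3-{[6-(benzyloxy)-4-hydroxy-3-(3-methylbutyl)-2-(triisopropylsiloxy)phenyl]methyl}-4-methoxy-5-methylphenyl]ethan-1-one
Product: 20 1-[3-(ArBn-methyl)-2-(benzyloxy)-6-hydroxy-5-(3-methylbutyl)-4-(triisopropylsiloxy)phenyl]-2-methylpropan-1-one
Conditions: i-PrCOCl (1.2 equiv), SnCl4 (2.2 equiv), CH2Cl2, −78 to −20 °C
Reagents that add atoms: isobutyryl chloride, CC(C)C(=O)Cl
Why: Friedel–Crafts acylation at C5′, the only unsubstituted carbon of rings A and B, which is activated by an ortho OH, an ortho OBn and a para OTIPS so that a mild Lewis acid at low temperature suffices, with any O-isobutyrate able to migrate only to this same carbon (Fries) and the product held as a chelated o-hydroxyketone.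

Step 11
Reactants: 20 1-[3-(ArBn-methyl)-2-(benzyloxy)-6-hydroxy-5-(3-methylbutyl)-4-(triisopropylsiloxy)phenyl]-2-methylpropan-1-one
Product: 21 1-[3-(ArBn-methyl)-2-(benzyloxy)-4,6-dihydroxy-5-(3-methylbutyl)phenyl]-2-methylpropan-1-one
Conditions: TBAF (1.1 equiv), AcOH (1.1 equiv), THF, 0 °C
Reagents that add atoms: none
Why: Fluoride cleavage of an aryl silyl ether, buffered with acetic acid and run while three phenols are still benzylated so that no strongly basic polyphenolate forms that could fragment at the methylene bridge.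

Step 12
Reactants: 21 1-[3-(ArBn-methyl)-2-(benzyloxy)-4,6-dihydroxy-5-(3-methylbutyl)phenyl]-2-methylpropan-1-one
Product: 22 1-{3-[(3-acetyl-2,4-dihydroxy-6-methoxy-5-methylphenyl)methyl]-2,4,6-trihydroxy-5-(3-methylbutyl)phenyl}-2-methylpropan-1-one (target)
Conditions: H2 (1 atm), 10% Pd/C, EtOAc–MeOH, rt
Reagents that add atoms: none
Why: Catalytic hydrogenolysis of the three aryl benzyl ethers under neutral conditions, to which the two hydrogen-bonded aryl ketones, the methyl ether and the diarylmethane C–C bonds are inert.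

Compound list
1 | 2-methylbenzene-1,3,5-triol | Cc1c(O)cc(O)cc1O | starting material
2 | 1-(2,4,6-trihydroxy-3-methylphenyl)ethan-1-one | CC(=O)c1c(O)cc(O)c(C)c1O | intermediate
3 | 1-(2,6-dihydroxy-4-methoxy-3-methylphenyl)ethan-1-one | CC(=O)c1c(O)cc(OC)c(C)c1O | intermediate
4 | 1-{3-[(dimethylamino)methyl]-2,6-dihydroxy-4-methoxy-5-methylphenyl}ethan-1-one | CC(=O)c1c(O)c(CN(C)C)c(OC)c(C)c1O | intermediate
5 | (3-acetyl-2,4-dihydroxy-6-methoxy-5-methylphenyl)-N,N,N-trimethylmethanaminium iodide | CC(=O)c1c(O)c(C[N+](C)(C)C)c(OC)c(C)c1O.[I-] | intermediate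
6 | 3-ethoxycyclobut-2-en-1-one | CCOC1=CC(=O)C1 | starting material
7 | cyclobutane-1,3-dione | O=C1CC(=O)C1 | intermediate
8 | 2-acetyl-3-hydroxy-5-methoxy-4-methyl-6-methylidenecyclohexa-2,4-dien-1-one (ortho-quinone methide, not isolated) | C=C1C(=O)C(C(C)=O)=C(O)C(C)=C1OC | intermediate
9 | 2-[(3-acetyl-2,4-dihydroxy-6-methoxy-5-methylphenyl)methyl]-3-hydroxycyclobut-2-en-1-one | O=C1CC(O)=C1Cc1c(OC)c(C)c(O)c(C(C)=O)c1O | intermediate
10 | 2-{[3-acetyl-2,4-bis(benzyloxy)-6-methoxy-5-methylphenyl]methyl}-3-(benzyloxy)cyclobut-2-en-1-one | O=C1CC(OCc2ccccc2)=C1Cc1c(OC)c(C)c(OCc2ccccc2)c(C(C)=O)c1OCc1ccccc1 | intermediate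
11 | ethyl 4-methylpentanoate | CCOC(=O)CCC(C)C | starting material
12 | lithium 1,1-dibromo-5-methylhex-1-en-2-olate (not isolated) | CC(C)CCC([O-])=C(Br)Br.[Li+] | intermediate
13 | lithium 5-methylhex-1-yn-1-olate (not isolated) | CC(C)CCC#C[O-].[Li+] | intermediate
14 | triisopropyl[(5-methylhex-1-yn-1-yl)oxy]silane | CC(C)CCC#CO[Si](C(C)C)(C(C)C)C(C)C | intermediate
15 | 2-(ArBn-methyl)-3-(benzyloxy)buta-1,3-dien-1-one (vinylketene, not isolated) | O=C=C(Cc1c(OC)c(C)c(OCc2ccccc2)c(C(C)=O)c1OCc1ccccc1)C(=C)OCc1ccccc1 | intermediate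
16 | 4-(ArBn-methyl)-4-[1-(benzyloxy)ethenyl]-2-(3-methylbutyl)-3-(triisopropylsiloxy)cyclobut-2-en-1-one (racemic, not isolated) | O=C1C(CCC(C)C)=C(O[Si](C(C)C)(C(C)C)C(C)C)C1(Cc1c(OC)c(C)c(OCc2ccccc2)c(C(C)=O)c1OCc1ccccc1)C(=C)OCc1ccccc1 | intermediate
17 | (3E)-4-(ArBn-methyl)-5-(benzyloxy)-2-(3-methylbutyl)-3-(triisopropylsiloxy)hexa-1,3,5-trien-1-one (ketene carbon and benzyloxyvinyl group cis, not isolated) | O=C=C(CCC(C)C)/C(O[Si](C(C)C)(C(C)C)C(C)C)=C(\C(=C)OCc1ccccc1)Cc1c(OC)c(C)c(OCc2ccccc2)c(C(C)=O)c1OCc1ccccc1 | intermediate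
18 | 4-(ArBn-methyl)-5-(benzyloxy)-2-(3-methylbutyl)-3-(triisopropylsiloxy)cyclohexa-2,4-dien-1-one (not isolated) | O=C1CC(OCc2ccccc2)=C(Cc2c(OC)c(C)c(OCc3ccccc3)c(C(C)=O)c2OCc2ccccc2)C(O[Si](C(C)C)(C(C)C)C(C)C)=C1CCC(C)C | intermediate
19 | 1-[2,6-bis(benzyloxy)-3-{[6-(benzyloxy)-4-hydroxy-3-(3-methylbutyl)-2-(triisopropylsiloxy)phenyl]methyl}-4-methoxy-5-methylphenyl]ethan-1-one | CC(C)CCc1c(O)cc(OCc2ccccc2)c(Cc2c(OC)c(C)c(OCc3ccccc3)c(C(C)=O)c2OCc2ccccc2)c1O[Si](C(C)C)(C(C)C)C(C)C | intermediate
20 | 1-[3-{[3-acetyl-2,4-bis(benzyloxy)-6-methoxy-5-methylphenyl]methyl}-2-(benzyloxy)-6-hydroxy-5-(3-methylbutyl)-4-(triisopropylsiloxy)phenyl]-2-methylpropan-1-one | CC(C)CCc1c(O)c(C(=O)C(C)C)c(OCc2ccccc2)c(Cc2c(OC)c(C)c(OCc3ccccc3)c(C(C)=O)c2OCc2ccccc2)c1O[Si](C(C)C)(C(C)C)C(C)C | intermediate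
21 | 1-[3-{[3-acetyl-2,4-bis(benzyloxy)-6-methoxy-5-methylphenyl]methyl}-2-(benzyloxy)-4,6-dihydroxy-5-(3-methylbutyl)phenyl]-2-methylpropan-1-one | CC(C)CCc1c(O)c(C(=O)C(C)C)c(OCc2ccccc2)c(Cc2c(OC)c(C)c(OCc3ccccc3)c(C(C)=O)c2OCc2ccccc2)c1O | intermediate
22 | 1-{3-[(3-acetyl-2,4-dihydroxy-6-methoxy-5-methylphenyl)methyl]-2,4,6-trihydroxy-5-(3-methylbutyl)phenyl}-2-methylpropan-1-one | COc1c(C)c(O)c(C(C)=O)c(O)c1Cc1c(O)c(CCC(C)C)c(O)c(C(=O)C(C)C)c1O | target

Total step count: 12.
Longest linear sequence: 10 steps (steps 1, 2, 3, 4, 6, 7, 9, 10, 11, 12). Steps 5 and 8 are one-step side branches.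

Steps most likely to fail

1. Step 9.
- The vinylogous-ester stabilisation of the 3-benzyloxycyclobutenone may slow the first electrocyclic opening. The temperature then needed could cause thermal drift of the siloxyalkyne to a silylketene.
- The (2+2) step may be retarded sterically at the fully substituted ketene carbon.
- The ketene may be intercepted by a flanking ether oxygen of ring A or by the product phenol.
- Photochemical opening is no remedy, because the o-benzyloxyacetophenone chromophore of ring A would undergo hydrogen abstraction.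
- Fallback, from 5 back to 22, by known chemistry throughout. Commercial 1-(2,4,6-trihydroxyphenyl)-2-methylpropan-1-one is C-prenylated (prenyl bromide, aq. KOH, 0 °C) to 1-[2,4,6-trihydroxy-3-(3-methylbut-2-en-1-yl)phenyl]-2-methylpropan-1-one F1. The side-chain alkene is saturated (H2, Pd/C, EtOAc) to 1-[2,4,6-trihydroxy-3-(3-methylbutyl)phenyl]-2-methylpropan-1-one F2. F2 is then stirred with 5 and K2CO3 in DMF. Quinone methide 8 is captured by the single free ring carbon of F2, which gives 22 directly. This is the classical union of two finished acylphloroglucinols and reuses the ring A building block unchanged.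

2. Step 6.
- The strained dione may undergo retro-Claisen ring cleavage or self-condensation under base.
- Its weakly nucleophilic enolate may lose the race against oligomerisation of the quinone methide.
- A second alkylation at C2 may occur.
- Fallback, from 5 back to 10. The four-membered ring is no longer used as a nucleophile. It is built on the ring A side chain by a ketene–ynol ether (2+2) cycloaddition.
  - Quinone methide 8, released from 5 with K2CO3, is trapped by Meldrum's acid to give 5-[(3-acetyl-2,4-dihydroxy-6-methoxy-5-methylphenyl)methyl]-2,2-dimethyl-1,3-dioxane-4,6-dione F3.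
  - Heating in wet pyridine expels acetone and CO2 and gives 8-acetyl-7-hydroxy-5-methoxy-6-methylchroman-2-one F4.
  - Lactone opening with aq. NaOH, then BnBr/K2CO3/DMF, gives benzyl 3-(ArBn)propanoate F5.
  - LiOH gives 3-(ArBn)propanoic acid F6.
  - (COCl)2 with catalytic DMF gives 3-(ArBn)propanoyl chloride F7.
  - Et3N dehydrochlorinates F7 in the presence of ethoxyacetylene. The ketene 3-(ArBn)prop-1-en-1-one F8 adds the alkyne to give racemic 4-(ArBn-methyl)-3-ethoxycyclobut-2-en-1-one F9.
  - Dilute HCl in THF hydrolyses the vinylogous ester to 2-(ArBn-methyl)-3-hydroxycyclobut-2-en-1-one F10.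
  - One O-benzylation under the conditions of step 7 gives 10.

3. Step 10.
- The Lewis acid may strip benzyl groups that sit next to carbonyl groups.
- Ipso-protonation at C1′ may cleave or scramble the methylene bridge.
- The reaction may stall at O-acylation.
- Fallback, from 19 back to 20, free of acylium ions and strong Lewis acids.
  - Phenylboronic-acid-templated ortho-hydroxyalkylation of the phenol (isobutyraldehyde, PhB(OH)2, catalytic propionic acid, toluene, reflux with water removal) gives the racemic 4-isopropyl-2-phenyl-4H-1,3,2-benzodioxaborin of ring B F11.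
  - Boronate exchange with propane-1,3-diol frees the racemic o-hydroxybenzylic alcohol 1-[2,6-bis(benzyloxy)-3-{[6-(benzyloxy)-4-hydroxy-5-(1-hydroxy-2-methylpropyl)-3-(3-methylbutyl)-2-(triisopropylsiloxy)phenyl]methyl}-4-methoxy-5-methylphenyl]ethan-1-one F12.
  - MnO2 in CH2Cl2 oxidises the benzylic alcohol to ketone 20.

Further compounds
F1 | step 9 | 1-[2,4,6-trihydroxy-3-(3-methylbut-2-en-1-yl)phenyl]-2-methylpropan-1-one | CC(C)C(=O)c1c(O)cc(O)c(CC=C(C)C)c1O
F2 | step 9 | 1-[2,4,6-trihydroxy-3-(3-methylbutyl)phenyl]-2-methylpropan-1-one | CC(C)C(=O)c1c(O)cc(O)c(CCC(C)C)c1O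
F3 | step 6 | 5-[(3-acetyl-2,4-dihydroxy-6-methoxy-5-methylphenyl)methyl]-2,2-dimethyl-1,3-dioxane-4,6-dione | CC1(C)OC(=O)C(Cc2c(OC)c(C)c(O)c(C(C)=O)c2O)C(=O)O1
F4 | step 6 | 8-acetyl-7-hydroxy-5-methoxy-6-methylchroman-2-one | CC(=O)c1c(O)c(C)c(OC)c2c1OC(=O)CC2
F5 | step 6 | benzyl 3-[3-acetyl-2,4-bis(benzyloxy)-6-methoxy-5-methylphenyl]propanoate | O=C(CCc1c(OC)c(C)c(OCc2ccccc2)c(C(C)=O)c1OCc1ccccc1)OCc1ccccc1
F6 | step 6 | 3-[3-acetyl-2,4-bis(benzyloxy)-6-methoxy-5-methylphenyl]propanoic acid | OC(=O)CCc1c(OC)c(C)c(OCc2ccccc2)c(C(C)=O)c1OCc1ccccc1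
F7 | step 6 | 3-[3-acetyl-2,4-bis(benzyloxy)-6-methoxy-5-methylphenyl]propanoyl chloride | ClC(=O)CCc1c(OC)c(C)c(OCc2ccccc2)c(C(C)=O)c1OCc1ccccc1
F8 | step 6 | 3-[3-acetyl-2,4-bis(benzyloxy)-6-methoxy-5-methylphenyl]prop-1-en-1-one (ketene) | O=C=CCc1c(OC)c(C)c(OCc2ccccc2)c(C(C)=O)c1OCc1ccccc1
F9 | step 6 | 4-{[3-acetyl-2,4-bis(benzyloxy)-6-methoxy-5-methylphenyl]methyl}-3-ethoxycyclobut-2-en-1-one (racemic) | CCOC1=CC(=O)C1Cc1c(OC)c(C)c(OCc2ccccc2)c(C(C)=O)c1OCc1ccccc1
F10 | step 6 | 2-{[3-acetyl-2,4-bis(benzyloxy)-6-methoxy-5-methylphenyl]methyl}-3-hydroxycyclobut-2-en-1-one | O=C1CC(O)=C1Cc1c(OC)c(C)c(OCc2ccccc2)c(C(C)=O)c1OCc1ccccc1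
F11 | step 10 | 4-isopropyl-2-phenyl-4H-1,3,2-benzodioxaborin of ring B, formed across O4′ and C5′ (racemic) | CC(C)CCc1c2OB(c3ccccc3)OC(C(C)C)c2c(OCc2ccccc2)c(Cc2c(OC)c(C)c(OCc3ccccc3)c(C(C)=O)c2OCc2ccccc2)c1O[Si](C(C)C)(C(C)C)C(C)C
F12 | step 10 | 1-[2,6-bis(benzyloxy)-3-{[6-(benzyloxy)-4-hydroxy-5-(1-hydroxy-2-methylpropyl)-3-(3-methylbutyl)-2-(triisopropylsiloxy)phenyl]methyl}-4-methoxy-5-methylphenyl]ethan-1-one (racemic) | CC(C)CCc1c(O)c(C(O)C(C)C)c(OCc2ccccc2)c(Cc2c(OC)c(C)c(OCc3ccccc3)c(C(C)=O)c2OCc2ccccc2)c1O[Si](C(C)C)(C(C)C)C(C)C
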